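Start with the easy question: which flask stands nearest the earlier run? Elm does, with the same D, the same temperature, half the X of the north-west run, and a longer time.

the same everywhere: D 0.12 M
- north-west: X 9.4 mM; temperature 60 °C; run made earlier
- elm: X 4.7 mM; temperature 60 °C; time 4.0 d
- birch: X 4.7 mM; at 60 °C until 3.0 d, from then on at 100 °C; time 4.0 d
- larch: X 4.7 mM; temperature 100 °C; time 4.0 d
- maple: X 4.7 mM; temperature 80 °C; time 4.0 d

north-west run (percent of the D charged): time / h: G / % = 0.833: 4.7; 1.33: 7.6; 2.00: 12.3; 2.50: 14.0; 4.00: 19.8; 6.00: 26.8; 10.0: 36.5

(standard deviation of a reading: 0.5 percentage points)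

1. the flask that comes out highest in amount of G, in percent of the D charged, or "all alike" when all lie within 1.5 percentage points (elm / birch / larch / maple / all alike)
2. G at the end, in percent of the D charged, elm
3. G at the end, in percent of the D charged, birch
4. G at the end, in percent of the D charged, larch
5. G at the end, in percent of the D charged, maple

What carries over from north-west to elm? Both directions of D + X <-> G + X carry X, and X is not consumed, so D's loss by this step is pseudo-first-order and its progress runs on X charge times time. Elm ends at 4.80 in multiples of that product at north-west's last reading, the X-clock. Clock 1 is the unit of the scale and the start is its zero: on this step, a flask at clock 1 at 60 °C stands where that last reading stands.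

Where is G at clock 0.500? That is north-west at 5.00 h, midway between the readings at 4.00 h and 6.00 h, so about 23.3%.

And the ceiling? A single exponential rise through that value and the last reading gives 53.8%, loosely, since each reading carries 0.5 percentage points. At elm's clock, 0.427% of that rise remains, so elm is past the bend.

The weak spot: what runs off the clock? D -> Z and D <-> L carry no X. Elm's plain time is 9.60 times north-west's, twice its clock, so those steps gain on G in elm, and I commit to elm below 53.8%.

And the hot flasks? Their clock reads 4.80 too, but north-west ran at 60 °C, so I give them no number.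

The forecast put elm first, with elm 50% (38% to 62%, centred below my ceiling), birch 43%, larch 38% and maple 44%: “Elm is probably highest, with low confidence”.

The flask gives elm highest at 45.2%, with maple 1.32%, birch 0.0776% and larch 0%.

    D + X ⇌ G + X, rate k1*[D]*[X] forward; the back reaction follows from the equilibrium constant (K = 0.660, k = 0.00590 L mol⁻¹ s⁻¹, Ea = 55.0 kJ mol⁻¹, ΔH = −55.0 kJ mol⁻¹)
    D + X ⇌ E + X, rate k2*[D]*[X] forward; the back reaction follows from the equilibrium constant (K = 0.170, k = 0.00280 L mol⁻¹ s⁻¹, Ea = 66.0 kJ mol⁻¹, ΔH = −42.0 kJ mol⁻¹)
    D ⇌ L (K = 1.90, k = 4.00 × 10⁻⁶ s⁻¹, Ea = 108 kJ mol⁻¹, ΔH = −46.0 kJ mol⁻¹)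
    D → Z (k = 2.00 × 10⁻⁵ s⁻¹, Ea = 121 kJ mol⁻¹)
    (constants at 80 °C)

Birch, on elm's clock, held 46.2% of G at the change of temperature and 0.0776% at the end. In elm, clock 2.40 at 2.00 d stood at 45.6% of G, and clock 4.80 stood at 45.2%, while Z went from 13.3% to 19.9%. North-west's recipe with elm's X, read at north-west's last time, sits at clock 0.500, where the readings put 23.3%, and it gives 23.5%.

The runs were generated by integration with made-up constants.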